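The readings stem from a simulated flask for substances that don't exist; noise was put on by code.

Open dimer is the product we want from this charge, and the next run hangs on one choice: feed one partner slowly, or charge both at the start.

| flask | starting material | activator | protic impurity | temperature | remark | time |
|---|---|---|---|---|---|---|
| ochre | 14 mM | 1.5 equiv | 14 mM | 10 °C | run made earlier |  |
| green | 14 mM | 0.75 equiv | 14 mM | 25 °C | run made earlier |  |
| teal | 14 mM | 1.1 equiv | 14 mM | 10 °C | run made earlier |  |
| summer | 14 mM | 1.50 equiv (fed, over 6.0 min) | 14.0 mM |  | the addition at −5 °C, then warmed to 25 °C; the feed brings no volume worth counting | 10 min |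
| winter | 14 mM | 1.50 equiv (fed, over 6.0 min) | 14.0 mM | 25 °C | all else is in the flask from the start; the feed brings no volume worth counting | 10 min |
| dusk | 14 mM (fed, over 6.0 min) | 1.50 equiv | 14.0 mM | 25 °C | all else is in the flask from the start; the feed brings no volume worth counting | 10 min |
| dawn | 14 mM | 1.50 equiv | 14.0 mM | 25 °C | everything together at the start | 10 min |

- ochre (time / min: open dimer / %, ring / %): 1.00: 13.3, 2.1; 2.00: 26.3, 3.2; 3.00: 33.5, 4.1; 4.00: 37.5, 5.4; 8.00: 45.8, 5.7; 12.0: 49.2, 5.6
- green (time / min: open dimer / %, ring / %): 0.417: 10.6, 2.2; 1.33: 31.7, 4.3; 2.00: 38.0, 3.6; 3.00: 45.2, 3.9; 5.00: 50.9, 3.2; 6.00: 53.0, 2.6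
- teal (time / min: open dimer / %, ring / %): 2.00: 22.1, 1.7; 4.00: 32.7, 3.7; 6.00: 38.4, 3.1; 8.00: 41.1, 4.9; 10.0: 43.3, 6.2; 12.0: 44.7, 5.0

(standard deviation of a reading: 0.5 percentage points)

- a species is counted by the starting material in it: one open dimer counts as two
- the analysis behind the earlier runs scatters by 0.5 percentage points, standard deviation

1. which flask leads in amount of open dimer, in percent of the starting material charged ("all alike" within 1.5 percentage points) (summer / winter / dusk / dawn / all alike)
2. how much open dimer is there at the end, in percent of the starting material charged: summer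
3. how much open dimer is there at the end, in percent of the starting material charged: winter
4. how much open dimer is there at the end, in percent of the starting material charged: dusk
5. how much open dimer is there at the end, in percent of the starting material charged: dawn

We take the opening speed from green's first reading and scale it to the activator of the new flasks:

clock = (0.417 min ÷ 10.6%) × (0.75 ÷ 1.50) = 1.97 min

This is the dimer clock: the time a flask at 25 °C with 1.50 equiv would need to put the whole charge into open dimer at its opening speed. It is a short estimate. At 2.00 min, ochre and teal stand in a dimer ratio of 1.19 for an activator ratio of 1.36, so the speed rises less than in proportion.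

A feed as long as the clock is the unit of our scale:

feed ÷ clock = 6.0 min ÷ 1.97 min = 3.05

Ochre's dimer flattens near half of the charge, so we take it that something competes. The feed of winter and dusk at 25 °C is longer than the clock, so we expect the competitor to have longer in those flasks than in dawn. So we charge dawn. We expect its dimer to pass green's 53.0%, reached at 6.00 min with half the activator, but we commit to no closer figure.

The forecast also names dawn as the leader, with 80%. It puts winter at 76% with “same selectivity”, dusk at 63% and summer at 56%.

The flasks give 64.3% in dawn, 50.6% in summer, 45.6% in winter and 35.8% in dusk.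

    activated form ⇌ ring (K = 1.00, k = 0.0200 s⁻¹, Ea = 75.0 kJ mol⁻¹, ΔH = −58.0 kJ mol⁻¹)
    2 activator → self-condensation product (k = 0.770 M⁻¹ s⁻¹, Ea = 42.0 kJ mol⁻¹)
    starting material + activator → activated form (k = 0.800 M⁻¹ s⁻¹, Ea = 63.0 kJ mol⁻¹)
    starting material + protic impurity → quenched substrate (k = 0.290 M⁻¹ s⁻¹, Ea = 42.0 kJ mol⁻¹)
    starting material + activated form → open dimer (k = 4.30 M⁻¹ s⁻¹, Ea = 42.0 kJ mol⁻¹)
    (constants at 25 °C)

In dawn, half of the dimer step's turnover is done by 0.820 min, which is sooner than the 2.8 min pseudo-first-order half-life of starting material by the impurity path. The clock of 1.97 min is also shorter than that half-life and the feed of 6.0 min longer, and winter ends with 43.1% quenched substrate against 25.9% in dawn. For the repeat of dawn at 10 °C, ochre's first reading gives a clock of 7.52 min, so 10 min spans 1.33 clocks against 5.08 in dawn, and that repeat still holds 14.2% of its starting material.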